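**Retrosynthetic overview**

1. Locants: C2 = C(CH3)(CH2OH), C4 = bridgehead CH, C5 = bridge CH2, C6 = quaternary bridgehead, C7 = CH–O, C8=C9(CO2H), C11 = CH–CHO, C12/C13 = CH2, C14 = ring-fusion CH. The last bond made is the C7–O ester bond (tricyclic hydroxy aldehyde 25 + silylated (Z)-hydroxy acid 32); one acidolysis then frees CO2H and both CH2OH groups.
2. Key disconnection C6–C14: quaternary C6 and oxygenated C7 are adjacent and shared by the cyclopentane (C6, C11, C12, C13, C14) and the cyclohexene (C4–C9). Moving C14 back from C6 to C7 gives a 1-methoxybicyclo[2.2.2]oct-2-ene (bridgeheads C4, C7) with a fused six-membered ring C6–C11–C12–C13–C14–C7 and a tertiary oxygen leaving group on C6 held antiperiplanar to C7–C14. A pinacol-type shift therefore contracts that ring to the cyclopentane, turns the bicyclo[2.2.2] into the bicyclo[3.2.1] skeleton and unveils C7=O next to C8=C9.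
3. The bicyclo[2.2.2]octene is opened at C7–C14 and C2–C4: intramolecular Diels–Alder reaction of the monocyclic methoxydienyl ester 19. Cycloaddition and shift are run in one flask (step 11).
4. 19 comes from methoxy enone 15 and (E)-allylboronate 9 by catalytic asymmetric allylboration (C6–C11) and ester dehydrogenation. This is the only step that introduces absolute configuration; the carbinol centre C6 then relays it to C2, C4 and C14 and ends, inverted, as the quaternary centre. The vinyl group on C11 is the masked CHO.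
5. Ring order: cyclohexene ring C4–C9 (Diels–Alder, step 6) → bicyclo[2.2.2]octene with fused cyclohexane (step 11, first half) → bicyclo[3.2.1]octenone with fused cyclopentane (step 11, second half).

Key step: step 11

Assumption: the (R)-dibromobinaphthol catalyst is taken to deliver the allyl unit of 9 to the carbonyl face of 15 on which C=O → C(OMe)= → CH2 runs clockwise, by analogy with aryl methyl ketones; if the sense is opposite, the (S)-catalyst is used and nothing else changes.

**Route**

Step 1
Reactants: 1 pent-4-yn-1-ol; 2 ethyl 2-(triphenyl-λ5-phosphanylidene)propanoate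
Product: 4 ethyl (2E)-2-methylhept-2-en-6-ynoate, via pent-4-ynal 3 (not isolated)
Conditions: PhI(OAc)2 (1.1 equiv), TEMPO (0.1 equiv), CH2Cl2, 20 °C; then 2 (1.2 equiv), 20 °C
Reagents that add atoms: none
Why: Nitroxyl-catalysed oxidation of the primary alcohol followed in the same flask by Wittig olefination with the stabilised ylide should give the (E)-trisubstituted enoate, the E geometry following from reversible addition of stabilised ylides; no stereocentre is formed.

Step 2
Reactants: 4 ethyl (2E)-2-methylhept-2-en-6-ynoate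
Product: 5 (2E)-2-methylhept-2-en-6-yn-1-ol
Conditions: i-Bu2AlH (2.2 equiv), CH2Cl2, −78 °C; aq. KNaC4H4O6
Reagents that add atoms: none
Why: 1,2-Reduction of the conjugated ester by the aluminium hydride at low temperature should give the allylic alcohol without touching the alkyne or the alkene geometry.

Step 3
Reactants: 5 (2E)-2-methylhept-2-en-6-yn-1-ol
Product: 6 tert-butyl(dimethyl){[(2E)-2-methylhept-2-en-6-yn-1-yl]oxy}silane
Conditions: t-BuMe2SiCl, imidazole, DMF, 20 °C
Reagents that add atoms: tert-butyl(chloro)dimethylsilane, CC(C)(C)[Si](C)(C)Cl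
Why: Standard silylation of a primary alcohol gives an ether that should survive base, heat, mild acid and oxidants until the last step.

Step 4
Reactants: 6 tert-butyl(dimethyl){[(2E)-2-methylhept-2-en-6-yn-1-yl]oxy}silane
Product: 8 2-[(1E,5E)-7-{[tert-butyl(dimethyl)silyl]oxy}-6-methylhepta-1,5-dien-1-yl]-1,3,2-dioxaborinane, via catechol boronate 7 (not isolated)
Conditions: catecholborane (1.1 equiv), THF, 70 °C; then propane-1,3-diol (1.5 equiv), 20 °C
Reagents that add atoms: catecholborane (1,3,2-benzodioxaborole), B1Oc2ccccc2O1; propane-1,3-diol, OCCCO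
Why: Syn hydroboration of the terminal alkyne (boron to the terminal carbon; the trisubstituted alkene reacts much more slowly) should give the (E)-alkenylboronate, and diol exchange gives the stable six-membered boronic ester.

Step 5
Reactants: 8 2-[(1E,5E)-7-{[tert-butyl(dimethyl)silyl]oxy}-6-methylhepta-1,5-dien-1-yl]-1,3,2-dioxaborinane
Product: 9 2-[(2E,6E)-8-{[tert-butyl(dimethyl)silyl]oxy}-7-methylocta-2,6-dien-1-yl]-1,3,2-dioxaborinane
Conditions: BrCH2Cl (1.5 equiv), n-BuLi (1.3 equiv), THF, −78 → 20 °C
Reagents that add atoms: bromochloromethane, ClCBr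
Why: Matteson homologation: (chloromethyl)lithium adds to boron and 1,2-migration of the alkenyl group with loss of chloride inserts one CH2 with retention of the (E)-geometry, giving the γ-substituted (E)-allylboronate.

Step 6
Reactants: 10 (1E)-1-methoxy-3-[(trimethylsilyl)oxy]buta-1,3-diene; 11 tert-butyl prop-2-enoate
Product: 12 tert-butyl 2-methoxy-4-[(trimethylsilyl)oxy]cyclohex-3-ene-1-carboxylate (racemic)
Conditions: toluene, 80 °C; concentrate, use crude
Reagents that add atoms: none
Why: Normal-demand Diels–Alder reaction in which the nucleophilic CH2 terminus of the diene bonds to the acrylate β-carbon, so the ester carbon ends next to the methoxy carbon; the two stereocentres formed are both erased later (steps 7 and 10).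

Step 7
Reactants: 12 tert-butyl 2-methoxy-4-[(trimethylsilyl)oxy]cyclohex-3-ene-1-carboxylate
Product: 14 tert-butyl 3-hydroxy-4-oxocyclohex-2-ene-1-carboxylate (racemic), via α-silyloxy ketone 13 (not isolated)
Conditions: mCPBA (1.1 equiv), NaHCO3, CH2Cl2, 0 °C; then 1 M HCl, THF, 20 °C
Reagents that add atoms: 3-chloroperoxybenzoic acid, OOC(=O)c1cccc(Cl)c1
Why: Rubottom oxidation of the silyl enol ether places oxygen on C7, and dilute acid then removes the silyl group and eliminates methanol through the enediol to give the hydrogen-bonded 2-hydroxy enone with unambiguous regiochemistry.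

Step 8
Reactants: 14 tert-butyl 3-hydroxy-4-oxocyclohex-2-ene-1-carboxylate
Product: 15 tert-butyl 3-methoxy-4-oxocyclohex-2-ene-1-carboxylate (racemic)
Conditions: (MeO)2SO2 (1.2 equiv), K2CO3, acetone, 20 °C
Reagents that add atoms: dimethyl sulfate, COS(=O)(=O)OC
Why: O-Alkylation of the acidic enol of the cyclic 1,2-dione with a hard electrophile should give the methyl enol ether, which masks the future C7 carbonyl and cannot aromatise because C9 is still sp3.

Step 9
Reactants: 15 tert-butyl 3-methoxy-4-oxocyclohex-2-ene-1-carboxylate; 9 2-[(2E,6E)-8-{[tert-butyl(dimethyl)silyl]oxy}-7-methylocta-2,6-dien-1-yl]-1,3,2-dioxaborinane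
Product: 17 tert-butyl (1RS,4R)-4-hydroxy-3-methoxy-4-[(3R,6E)-8-{[tert-butyl(dimethyl)silyl]oxy}-7-methylocta-1,6-dien-3-yl]cyclohex-2-ene-1-carboxylate, via borate ester 16 (not isolated)
Conditions: (R)-3,3'-dibromo-1,1'-bi-2-naphthol (5 mol %), t-BuOH (2 equiv), toluene, 20 °C; then aq. NaHCO3
Reagents that add atoms: none
Why: Chiral-diol-catalysed asymmetric allylboration of a ketone through a closed six-membered chair transition state should join C6 to the γ-carbon C11: the catalyst selects the carbonyl face and so sets the carbinol centre C6, the (E)-boronate with the methoxyvinyl ring carbon pseudo-equatorial sets C11 (chain anti to hydroxyl), and the ester-bearing ring carbon remains an epimer mixture that is erased in step 10.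

Step 10
Reactants: 17 tert-butyl (1RS,4R)-4-hydroxy-3-methoxy-4-[(3R,6E)-8-{[tert-butyl(dimethyl)silyl]oxy}-7-methylocta-1,6-dien-3-yl]cyclohex-2-ene-1-carboxylate
Product: 19 tert-butyl (4R)-5-methoxy-4-[(3R,6E)-8-{[tert-butyl(dimethyl)silyl]oxy}-7-methylocta-1,6-dien-3-yl]-4-[(trimethylsilyl)oxy]cyclohexa-1,5-diene-1-carboxylate, via bis-silyl ketene acetal 18 (not isolated)
Conditions: LiN(iPr)2 (2.2 equiv), THF, −78 °C; Me3SiCl (2.5 equiv), −78 → 20 °C; then Pd(OAc)2 (0.1 equiv), allyl methyl carbonate (1.5 equiv), MeCN, 50 °C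
Reagents that add atoms: chlorotrimethylsilane, C[Si](C)(C)Cl
Why: Saegusa-type dehydrogenation: the ester enolate is trapped as its silyl ketene acetal (the tertiary alkoxide is silylated at the same time), palladation at C9 and β-hydride loss from C4 give the conjugated diene, both C9 epimers converge, and the silyl cap keeps the tertiary oxygen from leaving.

Step 11
Reactants: 19 tert-butyl (4R)-5-methoxy-4-[(3R,6E)-8-{[tert-butyl(dimethyl)silyl]oxy}-7-methylocta-1,6-dien-3-yl]-4-[(trimethylsilyl)oxy]cyclohexa-1,5-diene-1-carboxylate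
Product: 22 tricyclic oxo-enoate (tert-butyl ester; C7=O conjugated with C8=C9; vinyl on C11; C3 as silyl ether; C2, C4, C6, C11, C14 as in the target), via Diels–Alder adduct 20 (not isolated), via tertiary carbinol 21 (not isolated)
Conditions: toluene (0.01 M), BHT (0.1 equiv), base-washed sealed tube, 150 °C; then 0 °C, TsOH·H2O (0.3 equiv), CH2Cl2 saturated with H2O, 0 → 20 °C
Reagents that add atoms: water, O
Why: On heating, the alkene tethered to C6 adds across the methoxydiene at C7 and C4 in an intramolecular [4+2] cycloaddition; acid then cleaves the tertiary silyl ether and ionises C6–O while the antiperiplanar C7–C14 bond migrates to C6 (pinacol-type 1,2-shift), and the O-methyl oxocarbenium ion at C7 is hydrolysed to the conjugated ketone. Both halves are known reaction types: Diels–Alder cyclisation of 6-alkenylcyclohexa-1,3-dienes, and the acid-catalysed rearrangement of 1-methoxybicyclo[2.2.2]oct-5-en-2-ols to bicyclo[3.2.1]octenones. The cycloaddition closes the bicyclo[2.2.2]octene (new bonds C7–C14 and C2–C4) and, through the three-atom tether, a chair-like six-membered ring C6–C11–C12–C13–C14–C7; the shift contracts this ring to the cyclopentane C6–C11–C12–C13–C14 by forming C6–C14 and at the same time converts the bicyclo[2.2.2]octene into the bicyclo[3.2.1]octenone. C4, C14 and C2 are set in the cycloaddition by the carbinol centre C6, because the tether reaches only the diene face on which it stands and only with C13 turned towards C6, and by the (E)-alkene, which places CH2OSi syn to the ene bridge and CH3 syn to C5; quaternary C6 is set in the shift by inversion (C14 enters anti to the leaving oxygen, with retention at C14), and C11 is carried through with its vinyl group equatorial. The step needs cycloaddition before aromatisation of the diene, which the silyl cap and base-washed glass should secure, and migration of C14 rather than C8 or C12, which is secured because the fused ring holds the leaving group syn to the ene bridge and thus antiperiplanar to C7–C14, C8 is deactivated by the ester, and only a shift from the methoxy-bearing C7 ends in an oxocarbenium ion.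

Step 12
Reactants: 22 tricyclic oxo-enoate
Product: 23 tricyclic allylic alcohol (C7–OH syn to the C2–C14 bridge, as in the target)
Conditions: NaBH4, CeCl3·7H2O, MeOH, −78 °C
Reagents that add atoms: none
Why: Luche 1,2-reduction of the enone, in which hydride should enter from the face of the one-carbon bridge C5 (the other face is screened by C14 and its inward hydrogen), giving the pseudo-equatorial C7 alcohol of the target.

Step 13
Reactants: 23 tricyclic allylic alcohol
Product: 25 tricyclic hydroxy aldehyde (C11–CHO), via vicinal diol 24 (not isolated)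
Conditions: OsO4 (2 mol %), NaIO4 (4 equiv), 2,6-lutidine (2 equiv), 1,4-dioxane/H2O 3:1, 20 °C
Reagents that add atoms: osmium tetroxide, O=[Os](=O)(=O)=O; sodium periodate, [Na+].[O-]I(=O)(=O)=O
Why: Lemieux–Johnson cleavage is selective for the monosubstituted vinyl group over the electron-poor trisubstituted enoate and unveils the aldehyde on the already fixed C11 under buffered conditions that should not epimerise it; the hydroxyl on C7 is trans to CHO and cannot form a lactol.

Step 14
Reactants: 26 7-bromoheptan-1-ol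
Product: 27 [(7-bromoheptyl)oxy](tert-butyl)dimethylsilane
Conditions: t-BuMe2SiCl, imidazole, CH2Cl2, 20 °C
Reagents that add atoms: tert-butyl(chloro)dimethylsilane, CC(C)(C)[Si](C)(C)Cl
Why: Standard silylation masks the ω-hydroxyl so that the acid cannot oligomerise in the esterification.

Step 15
Reactants: 27 [(7-bromoheptyl)oxy](tert-butyl)dimethylsilane
Product: 28 (7-{[tert-butyl(dimethyl)silyl]oxy}heptyl)triphenylphosphonium bromide
Conditions: PPh3, MeCN, 82 °C
Reagents that add atoms: triphenylphosphane, c1ccc(cc1)P(c1ccccc1)c1ccccc1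
Why: SN2 quaternisation of the primary bromide gives the Wittig salt.

Step 16
Reactants: 28 (7-{[tert-butyl(dimethyl)silyl]oxy}heptyl)triphenylphosphonium bromide; 29 methyl 9-oxononanoate
Product: 31 methyl (9Z)-16-{[tert-butyl(dimethyl)silyl]oxy}hexadec-9-enoate, via phosphorus ylide 30 (not isolated)
Conditions: NaN(SiMe3)2 (1.05 equiv), THF, −78 °C; then 29, −78 → 20 °C
Reagents that add atoms: none
Why: Wittig olefination of an aldehyde with a non-stabilised ylide under lithium-free conditions should give the (Z)-alkene by kinetic control.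

Step 17
Reactants: 31 methyl (9Z)-16-{[tert-butyl(dimethyl)silyl]oxy}hexadec-9-enoate
Product: 32 (9Z)-16-{[tert-butyl(dimethyl)silyl]oxy}hexadec-9-enoic acid
Conditions: LiOH (3 equiv), THF/H2O 3:1, 20 °C; then 1 M HCl to pH 4
Reagents that add atoms: lithium hydroxide, [Li+].[OH-]
Why: Saponification of the unhindered methyl ester leaves the primary silyl ether and the (Z)-alkene untouched.

Step 18
Reactants: 25 tricyclic hydroxy aldehyde; 32 (9Z)-16-{[tert-butyl(dimethyl)silyl]oxy}hexadec-9-enoic acid
Product: 33 fully protected target (C7 ester; tert-butyl ester; two silyl ethers; free CHO)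
Conditions: N-(3-dimethylaminopropyl)-N'-ethylcarbodiimide hydrochloride (1.5 equiv), 4-(dimethylamino)pyridine (0.2 equiv), CH2Cl2, 0 → 20 °C
Reagents that add atoms: none
Why: Steglich esterification acylates the only free hydroxyl (C7, pseudo-equatorial) with retention, and the aldehyde and its hindered α-centre should tolerate the mild acyl-transfer conditions.

Step 19
Reactants: 33 fully protected target
Product: 34 target CNP0148862.2
Conditions: CF3CO2H/CH2Cl2/H2O (10:30:1), 0 → 20 °C; evaporate; MeOH/pH 7 buffer, 20 °C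
Reagents that add atoms: none
Why: Acidolysis cleaves the tert-butyl ester by alkyl–oxygen fission and both primary silyl ethers, while the allylic acyloxy group (its ionisation disfavoured by the conjugated carboxyl), the (Z)-alkene and the aldehyde should survive; no stereocentre is touched.

**Compound list**

1 | pent-4-yn-1-ol | C#CCCCO | starting material
2 | ethyl 2-(triphenyl-λ5-phosphanylidene)propanoate | CCOC(=O)C(C)=P(c1ccccc1)(c1ccccc1)c1ccccc1 | starting material
3 | pent-4-ynal | C#CCCC=O | intermediate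
4 | ethyl (2E)-2-methylhept-2-en-6-ynoate | CCOC(=O)/C(C)=C/CCC#C | intermediate
5 | (2E)-2-methylhept-2-en-6-yn-1-ol | OC/C(C)=C/CCC#C | intermediate
6 | tert-butyl(dimethyl){[(2E)-2-methylhept-2-en-6-yn-1-yl]oxy}silane | CC(C)(C)[Si](C)(C)OC/C(C)=C/CCC#C | intermediate
7 | 2-[(1E,5E)-7-{[tert-butyl(dimethyl)silyl]oxy}-6-methylhepta-1,5-dien-1-yl]-1,3,2-benzodioxaborole | CC(C)(C)[Si](C)(C)OC/C(C)=C/CC/C=C/B1Oc2ccccc2O1 | intermediate
8 | 2-[(1E,5E)-7-{[tert-butyl(dimethyl)silyl]oxy}-6-methylhepta-1,5-dien-1-yl]-1,3,2-dioxaborinane | CC(C)(C)[Si](C)(C)OC/C(C)=C/CC/C=C/B1OCCCO1 | intermediate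
9 | 2-[(2E,6E)-8-{[tert-butyl(dimethyl)silyl]oxy}-7-methylocta-2,6-dien-1-yl]-1,3,2-dioxaborinane | CC(C)(C)[Si](C)(C)OC/C(C)=C/CC/C=C/CB1OCCCO1 | intermediate
10 | (1E)-1-methoxy-3-[(trimethylsilyl)oxy]buta-1,3-diene | CO/C=C/C(=C)O[Si](C)(C)C | starting material
11 | tert-butyl prop-2-enoate | C=CC(=O)OC(C)(C)C | starting material
12 | tert-butyl 2-methoxy-4-[(trimethylsilyl)oxy]cyclohex-3-ene-1-carboxylate (racemic) | COC1C=C(O[Si](C)(C)C)CCC1C(=O)OC(C)(C)C | intermediate
13 | tert-butyl 2-methoxy-4-oxo-3-[(trimethylsilyl)oxy]cyclohexane-1-carboxylate (diastereomer mixture) | COC1C(O[Si](C)(C)C)C(=O)CCC1C(=O)OC(C)(C)C | intermediate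
14 | tert-butyl 3-hydroxy-4-oxocyclohex-2-ene-1-carboxylate (racemic) | OC1=CC(CCC1=O)C(=O)OC(C)(C)C | intermediate
15 | tert-butyl 3-methoxy-4-oxocyclohex-2-ene-1-carboxylate (racemic) | COC1=CC(CCC1=O)C(=O)OC(C)(C)C | intermediate
16 | 1,3,2-dioxaborinan-2-yl borate ester of 17 at the tertiary oxygen | COC1=CC(C(=O)OC(C)(C)C)CC[C@@]1(OB2OCCCO2)[C@@H](C=C)CC/C=C(\C)CO[Si](C)(C)C(C)(C)C | intermediate
17 | tert-butyl (1RS,4R)-4-hydroxy-3-methoxy-4-[(3R,6E)-8-{[tert-butyl(dimethyl)silyl]oxy}-7-methylocta-1,6-dien-3-yl]cyclohex-2-ene-1-carboxylate | COC1=CC(C(=O)OC(C)(C)C)CC[C@@]1(O)[C@@H](C=C)CC/C=C(\C)CO[Si](C)(C)C(C)(C)C | intermediate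
18 | tert-butyl trimethylsilyl ketene acetal of 17, tertiary hydroxyl as trimethylsilyl ether | COC1=CC(=C(O[Si](C)(C)C)OC(C)(C)C)CC[C@@]1(O[Si](C)(C)C)[C@@H](C=C)CC/C=C(\C)CO[Si](C)(C)C(C)(C)C | intermediate
19 | tert-butyl (4R)-5-methoxy-4-[(3R,6E)-8-{[tert-butyl(dimethyl)silyl]oxy}-7-methylocta-1,6-dien-3-yl]-4-[(trimethylsilyl)oxy]cyclohexa-1,5-diene-1-carboxylate | COC1=CC(C(=O)OC(C)(C)C)=CC[C@@]1(O[Si](C)(C)C)[C@@H](C=C)CC/C=C(\C)CO[Si](C)(C)C(C)(C)C | intermediate
20 | Diels–Alder adduct: bicyclo[2.2.2]oct-2-ene (bridgeheads C4–H and C7–OMe; ene bridge C8=C9 with CO2tBu on C9; bridge C5H2–C6(OSiMe3); bridge C14H–C2(CH3)(CH2OSi)) with cyclohexane fused through C6–C11–C12–C13–C14 (C7 shared); OSiMe3 and CH2OSi syn to the ene bridge, CH3 syn to C5, vinyl on C11 equatorial | C[C@@]1(CO[Si](C)(C)C(C)(C)C)[C@H]2C[C@@]3(O[Si](C)(C)C)[C@@H](C=C)CC[C@@H]1[C@@]3(OC)C=C2C(=O)OC(C)(C)C | intermediate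
21 | tertiary carbinol of 20 (C6–OH) | C[C@@]1(CO[Si](C)(C)C(C)(C)C)[C@H]2C[C@@]3(O)[C@@H](C=C)CC[C@@H]1[C@@]3(OC)C=C2C(=O)OC(C)(C)C | intermediate
22 | tricyclic oxo-enoate: bicyclo[3.2.1]oct-3-en-2-one (C7=O, C8=C9–CO2tBu) with cyclopentane fused at C6–C14; vinyl on C11; C3 silyl ether; stereocentres as in the target | C[C@@]1(CO[Si](C)(C)C(C)(C)C)[C@H]2C[C@@]3(C(=O)C=C2C(=O)OC(C)(C)C)[C@@H](C=C)CC[C@@H]13 | intermediate
23 | tricyclic allylic alcohol (C7–OH as in the target) | C[C@@]1(CO[Si](C)(C)C(C)(C)C)[C@H]2C[C@@]3([C@@H](O)C=C2C(=O)OC(C)(C)C)[C@@H](C=C)CC[C@@H]13 | intermediate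
24 | vicinal diol from the vinyl group of 23 (new carbinol centre unassigned) | C[C@@]1(CO[Si](C)(C)C(C)(C)C)[C@H]2C[C@@]3([C@@H](O)C=C2C(=O)OC(C)(C)C)[C@@H](C(O)CO)CC[C@@H]13 | intermediate
25 | tricyclic hydroxy aldehyde (C7–OH, C11–CHO, tert-butyl ester, C3 silyl ether) | C[C@@]1(CO[Si](C)(C)C(C)(C)C)[C@H]2C[C@@]3([C@@H](O)C=C2C(=O)OC(C)(C)C)[C@@H](C=O)CC[C@@H]13 | intermediate
26 | 7-bromoheptan-1-ol | OCCCCCCCBr | starting material
27 | [(7-bromoheptyl)oxy](tert-butyl)dimethylsilane | CC(C)(C)[Si](C)(C)OCCCCCCCBr | intermediate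
28 | (7-{[tert-butyl(dimethyl)silyl]oxy}heptyl)triphenylphosphonium bromide | CC(C)(C)[Si](C)(C)OCCCCCCC[P+](c1ccccc1)(c1ccccc1)c1ccccc1.[Br-] | intermediate
29 | methyl 9-oxononanoate | COC(=O)CCCCCCCC=O | starting material
30 | (7-{[tert-butyl(dimethyl)silyl]oxy}heptylidene)triphenyl-λ5-phosphane | CC(C)(C)[Si](C)(C)OCCCCCCC=P(c1ccccc1)(c1ccccc1)c1ccccc1 | intermediate
31 | methyl (9Z)-16-{[tert-butyl(dimethyl)silyl]oxy}hexadec-9-enoate | COC(=O)CCCCCCC/C=C\CCCCCCO[Si](C)(C)C(C)(C)C | intermediate
32 | (9Z)-16-{[tert-butyl(dimethyl)silyl]oxy}hexadec-9-enoic acid | OC(=O)CCCCCCC/C=C\CCCCCCO[Si](C)(C)C(C)(C)C | intermediate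
33 | fully protected target (C7 ester of 25 with 32) | C[C@@]1(CO[Si](C)(C)C(C)(C)C)[C@H]2C[C@@]3([C@@H](OC(=O)CCCCCCC/C=C\CCCCCCO[Si](C)(C)C(C)(C)C)C=C2C(=O)OC(C)(C)C)[C@@H](C=O)CC[C@@H]13 | intermediate
34 | CNP0148862.2: C7 ester of the tricyclic hydroxy aldehyde acid with (9Z)-16-hydroxyhexadec-9-enoic acid | C[C@@]1(CO)[C@H]2C[C@@]3([C@@H](OC(=O)CCCCCCC/C=C\CCCCCCO)C=C2C(=O)O)[C@@H](C=O)CC[C@@H]13 | target

**Step count and risks**

Total step count: 19. Longest linear sequence: 12 steps (1–5, 9–13, 18, 19).

Most likely to fail, first: step 11. The cyclohexadiene may aromatise by loss of its oxygen substituents, or shift its double bonds by 1,5-hydrogen migration, faster than a cycloaddition that must join two fully substituted carbons; the acid stage could then also meet a mixture. The fallback sets out from 17 and comes back at 22. It makes the diene from an enone by γ-deprotonation, isolates the adduct and triggers the shift with a Lewis acid. Mild hydrolysis of the enol ether (pyridinium 4-toluenesulfonate, acetone/H2O) gives tert-butyl (1RS,4R)-4-hydroxy-3-oxo-4-[(3R,6E)-8-{[tert-butyl(dimethyl)silyl]oxy}-7-methylocta-1,6-dien-3-yl]cyclohexane-1-carboxylate F1. Dehydrogenation with 2-iodoxybenzoic acid (DMSO, 65 °C) gives the oxo-enoate tert-butyl (4R)-4-hydroxy-3-oxo-4-[(3R,6E)-8-{[tert-butyl(dimethyl)silyl]oxy}-7-methylocta-1,6-dien-3-yl]cyclohex-1-ene-1-carboxylate F2. tert-Butyldimethylsilyl triflate and Et3N (CH2Cl2, 0 °C) silylate the tertiary hydroxyl and enolise towards C4 to give the bis-silyl 1-silyloxydiene F3, which is more electron-rich and carries a poorer leaving group on C6. Heating (toluene, 130 °C) gives the bis-silyl Diels–Alder adduct F4. BF3·OEt2 (CH2Cl2, −40 °C) ionises the tertiary silyl ether anti to C7–C14 and the same shift gives 22.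

Second: step 9. The cyclic methoxy enone may sit in the chair transition state with the ring CH2, not the methoxyvinyl carbon, pseudo-equatorial, which inverts the C6/C11 relationship; facial control by the diol catalyst on this ketone class may also be weaker than on aryl ketones. The fallback sets out from 6 and comes back at 17, using the geometrically opposite reagent made by different chemistry. Lithiation of 6 (n-BuLi, THF, −78 °C) and reaction with 2-(iodomethyl)-1,3,2-dioxaborinane gives, by alkynyl 1,2-migration, the propargylic boronate 2-[(6E)-8-{[tert-butyl(dimethyl)silyl]oxy}-7-methyloct-6-en-2-yn-1-yl]-1,3,2-dioxaborinane F5. Semihydrogenation (H2, Pd/CaCO3 poisoned with Pb(OAc)2, quinoline) gives the (2Z,6E)-allylboronate F6. Its chair with the ring CH2 pseudo-equatorial and the chain axial leads, under diol catalysis with 15 (catalyst enantiomer chosen for the required C6 configuration), to the same C6/C11 arrangement, that is to 17.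

Third: step 12. Hydride may be delivered to the other face of the C7 carbonyl (the face of the two-carbon bridge), giving the pseudo-axial alcohol. The fallback sets out from 22 and comes back at 23, correcting by inversion instead of by direct reduction. The reduction product, the C7-epimeric allylic alcohol F7, is subjected to Mitsunobu inversion (PPh3, diisopropyl azodicarboxylate, 4-nitrobenzoic acid, toluene, 0 → 20 °C) to give the 4-nitrobenzoate F8 with the target configuration at C7. Methanolysis (K2CO3, MeOH, 0 °C) gives 23.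

**Further compounds**

F1 | step 11 | tert-butyl (1RS,4R)-4-hydroxy-3-oxo-4-[(3R,6E)-8-{[tert-butyl(dimethyl)silyl]oxy}-7-methylocta-1,6-dien-3-yl]cyclohexane-1-carboxylate | O=C1CC(C(=O)OC(C)(C)C)CC[C@@]1(O)[C@@H](C=C)CC/C=C(\C)CO[Si](C)(C)C(C)(C)C
F2 | step 11 | tert-butyl (4R)-4-hydroxy-3-oxo-4-[(3R,6E)-8-{[tert-butyl(dimethyl)silyl]oxy}-7-methylocta-1,6-dien-3-yl]cyclohex-1-ene-1-carboxylate | O=C1C=C(C(=O)OC(C)(C)C)CC[C@@]1(O)[C@@H](C=C)CC/C=C(\C)CO[Si](C)(C)C(C)(C)C
F3 | step 11 | tert-butyl (4R)-4,5-bis{[tert-butyl(dimethyl)silyl]oxy}-4-[(3R,6E)-8-{[tert-butyl(dimethyl)silyl]oxy}-7-methylocta-1,6-dien-3-yl]cyclohexa-1,5-diene-1-carboxylate | CC(C)(C)[Si](C)(C)OC1=CC(C(=O)OC(C)(C)C)=CC[C@@]1(O[Si](C)(C)C(C)(C)C)[C@@H](C=C)CC/C=C(\C)CO[Si](C)(C)C(C)(C)C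
F4 | step 11 | bis-silyl Diels–Alder adduct (as 20, with tert-butyldimethylsilyloxy on C6 and on bridgehead C7) | C[C@@]1(CO[Si](C)(C)C(C)(C)C)[C@H]2C[C@@]3(O[Si](C)(C)C(C)(C)C)[C@@H](C=C)CC[C@@H]1[C@@]3(O[Si](C)(C)C(C)(C)C)C=C2C(=O)OC(C)(C)C
F5 | step 9 | 2-[(6E)-8-{[tert-butyl(dimethyl)silyl]oxy}-7-methyloct-6-en-2-yn-1-yl]-1,3,2-dioxaborinane | CC(C)(C)[Si](C)(C)OC/C(C)=C/CCC#CCB1OCCCO1
F6 | step 9 | 2-[(2Z,6E)-8-{[tert-butyl(dimethyl)silyl]oxy}-7-methylocta-2,6-dien-1-yl]-1,3,2-dioxaborinane | CC(C)(C)[Si](C)(C)OC/C(C)=C/CC/C=C\CB1OCCCO1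
F7 | step 12 | C7-epimeric tricyclic allylic alcohol (hydroxyl syn to the C5 bridge) | C[C@@]1(CO[Si](C)(C)C(C)(C)C)[C@H]2C[C@@]3([C@H](O)C=C2C(=O)OC(C)(C)C)[C@@H](C=C)CC[C@@H]13
F8 | step 12 | 4-nitrobenzoate of 23 (C7 configuration of the target) | C[C@@]1(CO[Si](C)(C)C(C)(C)C)[C@H]2C[C@@]3([C@@H](OC(=O)c4ccc(cc4)[N+](=O)[O-])C=C2C(=O)OC(C)(C)C)[C@@H](C=C)CC[C@@H]13
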